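Count first what the charges of this flask allow, since the readings stop moving.

| flask | starting material | reagent | capture agent | free catalyst | second catalyst | temperature | remark | time |
|---|---|---|---|---|---|---|---|---|
| Thursday's | 0.30 M | 0.24 M | 6 mM | 0.60 mM | 0.20 mM | 0 °C | the very flask that is asked about, followed so far |  |
| Saturday's | 0.15 M | 0.24 M | 6 mM | 0.60 mM | 0.20 mM | −15 °C | run made earlier |  |
| flask | 0.30 M | 0.240 M | 6.00 mM | 0.60 mM | 0.20 mM | 0 °C |  | 8.0 d |

- Thursday's (time / h: target / %): 20.0: 70; 60.0: 82; 96.0: 80; 144: 81
- Saturday's (time / h: target / %): 12.0: 42; 40.0: 84; 60.0: 93; 96.0: 92

(readings scatter by 2 percentage points)

- teal: at 8.0 d add free catalyst, 100% of the amount charged, then wait 4.0 d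
- red: at 8.0 d add reagent, 100% of the amount charged, then wait 4.0 d
- ochre: at 8.0 d raise the temperature by 15 K, then wait 4.0 d
- violet: at 8.0 d take out 90% of the target then present, then wait 4.0 d
- green: change nothing and wait 4.0 d more

- what is taken out of target is counted as made
- candidate steps: reagent + second catalyst + open intermediate -> second catalyst + target; starting material + free catalyst <-> free catalyst + open intermediate; open intermediate + capture agent -> trapped intermediate
- "the catalyst" is free catalyst with its forms; second catalyst is a second catalyst
- additions bring no volume worth counting

- target, in percent of the starting material first charged, at 8.0 d
- the option that brings most further target ("none" if no option brings more than 2 percentage points) (teal / red / ochre / violet / green / none)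
- target present, with what was taken out counted in, in percent of the starting material first charged, after red
- target present, with what was taken out counted in, in percent of the starting material first charged, after green

The free catalyst turns starting material into open intermediate. Open intermediate then takes one reagent on the second catalyst to give target, or one capture agent to give trapped intermediate. So I compare two shares for Thursday's flask: c(reagent)/c(starting material), 80.0%, and the share left once capture agent has taken its full charge, 98.0%. The smaller, 80.0%, I call the ceiling: the lesser of these two shares of the charge. Here the reagent share is the smaller, so reagent is the limiting reagent.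

Thursday's readings from 60.0 h on average 81.0%, so I commit to 80.0% at 8.0 d, with nothing gained by waiting. Saturday's flask, with a reagent share of 160%, last reads 92%, so target in that flask stands above 80.0%.

Now I put that answer back and go round again. Red adds 100% of the reagent charge, the reagent share passes the capture share, and the ceiling rises to 98.0%. The other options change neither share. Thursday's flask showed 70% by 20.0 h, and red waits 4.0 d, which should do if both catalysts still work.

The forecast gives 80.5% now, red as best, 97% after red and 80.5% after green, holding that “reagent has run out rather than the catalysts having died”. My figures stand 0.5 percentage points below its first and 1 point above its third.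

The flask gives 80.0%, with red best at 18 points further, 98.0% after red and 80.0% after green.

    reagent + second catalyst + open intermediate → second catalyst + target (k = 9500 /M²/h, Ea = 38.0 kJ/mol)
    starting material + free catalyst ⇌ free catalyst + open intermediate (K = 1.20, k = 600 /M/h, Ea = 48.0 kJ/mol, ΔH = −34.0 kJ/mol)
    open intermediate + capture agent → trapped intermediate (k = 1.90 /M/h, Ea = 48.0 kJ/mol)
    (constants at 0 °C)

In Thursday's flask at 2.27 h, the half-life of reagent by the target step is 4.4 h, far shorter than the 8.0 d of the run. At 192 h free reagent stands at 0% and target at the ceiling of 80.0%, while red's ceiling of 98.0% is met at 98.0%. In the neighbouring flask with 0.75 M of starting material the ceiling reckons to 32.0%, and that flask stands at 32.0%.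

(The readings are calculated with made-up constants; noise was put on by code.)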